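**Retrosynthetic overview**
- The 2-pyranone is made last. An acid-triggered, pinacol-type one-atom ring expansion (−H2O) moves the lactone oxygen of a 5-(1-hydroxyalkyl)-5-methylbutenolide from C5 to the carbinol carbon. This is the key, higher-risk step.
- The butenolide carbinol comes from a vinylogous aldol (C5–C6 bond) between 3,4-dimethoxy-5-methylfuran-2(5H)-one and 11-(methylsulfanyl)undecanal.
- The furanone comes from 4π ring opening and lactonisation of the MeLi adduct of dimethyl squarate. C2–C5 and both OMe groups are bought in place.
- The aldehyde comes from 11-bromoundecan-1-ol by NaSMe displacement and then oxidation.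
- Ring order: cyclobutene (purchased) → butenolide → 2-pyranone. The usual tricarbonyl cyclisation to a 4-hydroxy-2-pyrone followed by O-methylation, with its α/γ-pyrone regiochemistry problem, is deliberately avoided.

Assumption: the target SMILES contains no stereocentre and no stereogenic double bond, so the target is achiral and the single-enantiomer requirement does not apply. The racemic sp3 centres in 2, 3 and 7 all become sp2 in the last step.

**Step 1**
Reactants: 1, dimethyl squarate (3,4-dimethoxycyclobut-3-ene-1,2-dione)
Product: 2, (±)-4-hydroxy-2,3-dimethoxy-4-methylcyclobut-2-en-1-one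
Conditions: MeLi (1.05 equiv), THF, −78 °C; sat. aq NH4Cl, −78 °C → rt
Reagents that add atoms: methyllithium, [Li]C
Why: This is a 1,2-addition of a hard organolithium to the strained squarate carbonyl; the resulting alkoxide deactivates the remaining vinylogous-ester carbonyl, so addition stops at one methyl, and the new stereocentre is racemic and is erased later.

**Step 2**
Reactants: 2
Product: 3, (±)-3,4-dimethoxy-5-methylfuran-2(5H)-one
Conditions: p-xylene (0.05 M), reflux (138 °C), N2, base-washed glassware
Reagents that add atoms: none
Why: This is the Moore-type cyclobutenone rearrangement, in which reversible thermal 4π electrocyclic opening gives the hydroxyvinylketene; with no unsaturated C4 substituent to intercept it, the OH-inward isomer is drained by attack of the hydroxyl on the ketene and tautomerisation to the conjugated butenolide (C5 racemic).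

**Step 3**
Reactants: 4, 11-bromoundecan-1-ol
Product: 5, 11-(methylsulfanyl)undecan-1-ol
Conditions: NaSMe (1.2 equiv), DMF, 0 °C → rt
Reagents that add atoms: sodium methanethiolate, C[S-].[Na+]
Why: This is an SN2 displacement of a primary bromide by a soft thiolate, which is not basic enough to deprotonate or engage the free alcohol.

**Step 4**
Reactants: 5
Product: 6, 11-(methylsulfanyl)undecanal
Conditions: SO3·py, DMSO, Et3N, CH2Cl2, 0 °C → rt
Reagents that add atoms: none
Why: This is a Parikh–Doering oxidation; activated DMSO does not transfer oxygen, so the dialkyl sulfide survives and the reaction stops at the aldehyde.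

**Step 5**
Reactants: 3, 3,4-dimethoxy-5-methylfuran-2(5H)-one; 6, 11-(methylsulfanyl)undecanal
Product: 7, 5-[1-hydroxy-11-(methylsulfanyl)undecyl]-3,4-dimethoxy-5-methylfuran-2(5H)-one (racemic mixture of diastereomers)
Conditions: 3, LDA (1.05 equiv), THF, −78 °C, 30 min; then 6 (1.1 equiv), −78 °C, 1 h; AcOH quench at −78 °C
Reagents that add atoms: none
Why: This is a vinylogous aldol of a tetronate-type dienolate (an aromatic 2-oxidofuran; C5–H is the only acidic site), which reacts at C5 so the vinylogous-carbonate conjugation is kept; the cold acidic quench limits retro-aldol, and neither new stereocentre needs control because both are destroyed in Step 6.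

**Step 6**
Reactants: 7
Product: 8, 3,4-dimethoxy-5-methyl-6-[10-(methylsulfanyl)decyl]-2H-pyran-2-one (target)
Conditions: p-TsOH·H2O (0.3 equiv), PhMe, reflux, Dean–Stark
Reagents that add atoms: none (net loss of H2O)
Why: Proposed new method: protonation of the lactone carbonyl should trigger A_AL1 ionisation of the tertiary, allylic C5–O bond (the cation is delocalised to the 3-OMe-bearing carbon as an oxocarbenium); the adjacent carbinol C–H then shifts or is lost as in a pinacol rearrangement of a tert/sec diol monoester, giving the (Z)-2,3-dimethoxy-4-methyl-5-oxo-enoic acid, whose enol lactonises and dehydrates to the 2-pyranone; a second pathway, translactonisation to the 5-hydroxy-5,6-dihydropyranone followed by E1 loss of the tertiary allylic OH, leads to the same product; the closest known reactions are the pinacol/semipinacol rearrangement, acidolysis of tert-alkyl esters, and acid cyclodehydration of 5-oxo-2-enoic acids to 2-pyranones; the thioether and the enol methyl ethers tolerate catalytic non-oxidising acid when water is removed.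

**Atom origin in 8**
- C2–C5, the C2 carbonyl oxygen and both OMe groups come from 1.
- The 5-methyl group comes from MeLi.
- C6, ring O1 and the ten chain carbons come from 4.
- The SMe group comes from NaSMe.
- Mass balance for the last step: 7 (C19H34O5S) − H2O = 8 (C19H32O4S).

**Compound list**
1 | dimethyl squarate | COC1=C(OC)C(=O)C1=O | starting material
2 | (±)-4-hydroxy-2,3-dimethoxy-4-methylcyclobut-2-en-1-one | COC1=C(OC)C(C)(O)C1=O | intermediate (racemic)
3 | (±)-3,4-dimethoxy-5-methylfuran-2(5H)-one | COC1=C(OC)C(=O)OC1C | intermediate (racemic)
4 | 11-bromoundecan-1-ol | OCCCCCCCCCCCBr | starting material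
5 | 11-(methylsulfanyl)undecan-1-ol | CSCCCCCCCCCCCO | intermediate
6 | 11-(methylsulfanyl)undecanal | CSCCCCCCCCCCC=O | intermediate
7 | 5-[1-hydroxy-11-(methylsulfanyl)undecyl]-3,4-dimethoxy-5-methylfuran-2(5H)-one | COC1=C(OC)C(=O)OC1(C)C(O)CCCCCCCCCCSC | intermediate (racemic, diastereomer mixture)
8 | 3,4-dimethoxy-5-methyl-6-[10-(methylsulfanyl)decyl]-2H-pyran-2-one | COc1c(C)c(CCCCCCCCCCSC)oc(=O)c1OC | target (achiral)

**Total step count:** 6
**Longest linear sequence:** 4 steps (1→2→3→7→8; the branch 4→5→6→7→8 is also 4 steps)

**Steps most likely to fail**
1. **Step 6, ring expansion.**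
   - Risk: acid retro-aldol, or re-closure to the butenolide, may outrun the hydride shift.
   - Fallback: replace cationic C–O ionisation with reductive cleavage. Oxidise 7 (Parikh–Doering) to the 5-acylbutenolide, cleave the α-acyloxy-ketone C5–O bond with SmI2 (THF/MeOH, −78 °C) to the (Z)-δ-keto acid, then close with TFAA/TFA.
2. **Step 5, quaternary-centre vinylogous aldol.**
   - Risk: retro-aldol, aldehyde enolisation, or attack at C3.
   - Fallback: convert 3 to the isolated 2-(tert-butyldimethylsilyloxy)furan and run a BF3·OEt2 vinylogous Mukaiyama aldol. This is γ-selective and should be far less prone to retro-aldol than the lithium aldolate. If the carbinol is then carried forward as its silyl ether, that ether would be a true semipinacol substrate for Step 6 and could not undergo retro-aldol.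
3. **Step 2, thermal cyclobutenone → furanone.**
   - Risk: the preference for outward rotation of OH slows lactonisation, and MeOH may be lost to give the cyclobutenedione.
   - Fallback: abandon the electrocyclic route to 3. Start from 4-methoxy-5-methylfuran-2(5H)-one (methyl 5-methyltetronate), brominate at C3 with NBS, and install the 3-OMe by Cu-mediated methoxylation.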